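The target is a 3',6''-linked biflavone whose single methyl ether sits on C4' of unit 1, directly beside the interflavone bond at C3'. These two adjacent carbons of ring B of unit 1 are treated as the two carbons of an aryl methoxyalkyne, and ring B is grown around them. One thermal operation with methyl coumalate forms C2'–C3' and C4'–C5', expels CO2, fixes the biaryl pattern, places the methyl ether and leaves an ester on C1' for the first chromenone. The precursor is a 2,4,6-trioxygenated phenyl methoxyalkyne: MOM on the para oxygen, hydrogenolysable ethers on both ortho oxygens, so unit 2 can close only through the para oxygen, giving the C6'' linkage.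

Key step: step 5

Assumption: the SMILES shows no stereocentre and no axial descriptor, so the C3'–C6'' axis is treated as freely rotating and no stereocontrol is planned.

Design notes:
- **Ortho protecting groups.** Plain benzyl ethers are not carried through the C–H borylation, because their unhindered meta and para C–H bonds would compete. The two ortho oxygens of ring A of unit 2 therefore carry 4-methylbenzyl groups. Every ring C–H of these groups has an ortho neighbour, and they fall in the same final hydrogenolysis.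
- **Halide.** An iodide is used because the C–X bond is flanked by two ethers on an electron-rich ring.
- **Step economy.** The methyl ester enters a crossed Claisen condensation directly, and MOM removal is merged with the first ring closure.
- **Acetyl group of unit 2.** It is installed by iodination and Stille coupling. Lewis-acid acylation would endanger the ether next to the new carbonyl, and with it the distinction between the ortho and para oxygens.

Step 1
Reactants: 1 2-iodoresorcinol
Product: 2 2-iodo-1,3-bis[(4-methylbenzyl)oxy]benzene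
Conditions: 4-methylbenzyl bromide (2.3 equiv), K2CO3, DMF, 25 to 50 °C
Reagents that add atoms: 4-methylbenzyl bromide, Cc1ccc(CBr)cc1
Why: Williamson ether synthesis in which both phenoxides of 1 are alkylated by the benzylic bromide under carbonate conditions that leave the C–I bond alone.

Step 2
Reactants: 2 2-iodo-1,3-bis[(4-methylbenzyl)oxy]benzene
Product: 4 4-iodo-3,5-bis[(4-methylbenzyl)oxy]phenol, via aryl pinacol boronate 3 (not isolated)
Conditions: [Ir(OMe)(cod)]2 (1.5 mol %), dtbpy (3 mol %), B2pin2 (1.0 equiv), THF, 40 °C; then 30% aq H2O2, aq NaOH, THF, 0 °C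
Reagents that add atoms: bis(pinacolato)diboron, CC1(C)OB(OC1(C)C)B1OC(C)(C)C(C)(C)O1 (boron and pinacolate of 3 only); hydrogen peroxide, OO (phenol oxygen of 4)
Why: Sterically governed iridium-catalysed aromatic C–H borylation and oxidation of the C–B bond in one flask; C5–H is the only aromatic C–H of 2 without an ortho substituent, aryl iodides are tolerated by this catalyst, and alkaline peroxide turns the boronate into the phenol by 1,2-aryl migration.

Step 3
Reactants: 4 4-iodo-3,5-bis[(4-methylbenzyl)oxy]phenol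
Product: 5 2-iodo-5-(methoxymethoxy)-1,3-bis[(4-methylbenzyl)oxy]benzene
Conditions: MOMCl, i-Pr2NEt, CH2Cl2, 0 to 25 °C
Reagents that add atoms: chloromethyl methyl ether (MOMCl), COCCl
Why: Standard O-alkylation of a phenol to its acetal; MOM stands up to organozinc reagents, neutral heating and NaH, and falls later in the acid step that closes the first chromenone.

Step 4
Reactants: 5 2-iodo-5-(methoxymethoxy)-1,3-bis[(4-methylbenzyl)oxy]benzene; 6 chloroacetaldehyde dimethyl acetal
Product: 9 2-(methoxyethynyl)-5-(methoxymethoxy)-1,3-bis[(4-methylbenzyl)oxy]benzene, via methoxyethynyllithium 7 (not isolated), via methoxyethynylzinc chloride 8 (not isolated)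
Conditions: 6 (2 equiv), LiNEt2 (3.1 equiv per 6, from Et2NH and n-BuLi), THF, 0 °C; ZnCl2 (2 equiv per 6), 0 °C; then 5, Pd(PPh3)4 (5 mol %), THF, 25 to 50 °C; filtration through basic Al2O3
Reagents that add atoms: lithium diethylamide, [Li]N(CC)CC (lithium of 7 only); ZnCl2, Cl[Zn]Cl (zinc and chlorine of 8 only)
Why: Amide-induced loss of methanol and HCl from 6 followed by deprotonation gives the lithium acetylide, transmetalation gives the alkynylzinc halide, and the Negishi coupling of alkoxyethynylzinc halides with aryl iodides under zerovalent palladium is established chemistry.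

Step 5
Reactants: 9 2-(methoxyethynyl)-5-(methoxymethoxy)-1,3-bis[(4-methylbenzyl)oxy]benzene; 10 methyl coumalate
Product: 12 methyl 4-methoxy-3-{4-(methoxymethoxy)-2,6-bis[(4-methylbenzyl)oxy]phenyl}benzoate, via bridged bicyclic lactone 11 (not isolated)
Conditions: 10 (2 equiv, freshly sublimed), 2,6-di-tert-butylpyridine (10 mol %), dry degassed o-xylene (0.5 M), sealed tube, 140 °C
Reagents that add atoms: none
Why: The methoxy oxygen raises the HOMO of the triple bond of 9, which adds across C3 and C6 of the electron-poor diene of 10 in an inverse-electron-demand Diels–Alder reaction that is probably asynchronous, the aryl-bearing alkyne carbon bonding to C6 ahead of the methoxy-bearing carbon bonding to C3. The bridged lactone 11 then loses CO2 by retro-[4+2] at the same temperature, so ring B of unit 1 is closed by an intermolecular [4+2] cycloaddition followed by cycloreversion and aromatisation, with C2'–C3' and C4'–C5' as the new bonds. The closest known reaction type is the benzannulation of 2-pyranone-5-carboxylates with ynamines, alkynyl ethers and ketene acetals. The two bridgehead stereocentres of 11 are erased on aromatisation and 12 has none, so no stereocontrol is required. Regioselectivity is what the step needs: the oxygen lone pair polarises the alkyne more strongly than the aryl ring does (electrophiles such as the proton also attack aryl alkynyl ethers at the aryl-bearing carbon), and C6 of 10, β to the ester and at the end of the vinylogous lactone, is its most electrophilic diene terminus, so methoxy ends para and aryl meta to the ester. A methyl alkynyl ether has no β-hydrogen for retro-ene collapse to a ketene, and the diene can approach over the face of the aryl ring, away from the in-plane ortho ethers, in a geometry that already resembles the twisted biaryl.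

Step 6
Reactants: 13 2,4,6-trihydroxyacetophenone
Product: 14 1-[2,4-bis(benzyloxy)-6-hydroxyphenyl]ethan-1-one
Conditions: BnBr (2.05 equiv), K2CO3, DMF, 25 to 60 °C
Reagents that add atoms: benzyl bromide, BrCc1ccccc1
Why: Chemoselective Williamson etherification in which the hydroxyl hydrogen-bonded to the ketone is the least nucleophilic, so two equivalents of bromide stop at the diether, a standard preparation of this acetophenone.

Step 7
Reactants: 12 methyl 4-methoxy-3-{4-(methoxymethoxy)-2,6-bis[(4-methylbenzyl)oxy]phenyl}benzoate; 14 1-[2,4-bis(benzyloxy)-6-hydroxyphenyl]ethan-1-one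
Product: 15 1-[2,4-bis(benzyloxy)-6-hydroxyphenyl]-3-(4-methoxy-3-{4-(methoxymethoxy)-2,6-bis[(4-methylbenzyl)oxy]phenyl}phenyl)propane-1,3-dione
Conditions: 14 (1.5 equiv), NaH (4 equiv), THF, reflux; cold aq NH4Cl
Reagents that add atoms: none
Why: Crossed Claisen condensation in which the phenoxide-enolate of 14 attacks the non-enolisable ester 12 and deprotonation of the β-diketone drives the reaction, an ester route known for 5,7-dioxygenated flavones that replaces the longer acid chloride and Baker–Venkataraman sequence.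

Step 8
Reactants: 15 the β-diketone of step 7
Product: 16 5,7-bis(benzyloxy)-2-(3-{4-hydroxy-2,6-bis[(4-methylbenzyl)oxy]phenyl}-4-methoxyphenyl)-4H-chromen-4-one
Conditions: conc. HCl (a few equiv), MeOH–THF 1:1, 60 °C
Reagents that add atoms: none
Why: Acid-catalysed cyclodehydration of the o-hydroxyaryl β-diketone closes the pyranone of unit 1 while the same methanolic acid transacetalises the MOM group, and aryl benzyl-type ethers survive dilute HCl at this temperature.

Step 9
Reactants: 16 5,7-bis(benzyloxy)-2-(3-{4-hydroxy-2,6-bis[(4-methylbenzyl)oxy]phenyl}-4-methoxyphenyl)-4H-chromen-4-one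
Product: 17 5,7-bis(benzyloxy)-2-(3-{4-hydroxy-3-iodo-2,6-bis[(4-methylbenzyl)oxy]phenyl}-4-methoxyphenyl)-4H-chromen-4-one
Conditions: NIS (1.0 equiv), DMF, −20 to 0 °C
Reagents that add atoms: N-iodosuccinimide, O=C1CCC(=O)N1I
Why: Electrophilic aromatic iodination in which the free phenol ring is by far the most activated ring of 16 and its only two open positions, both ortho to the hydroxyl, are equivalent by symmetry, so only one monoiodide can form.

Step 10
Reactants: 17 the iodophenol of step 9; 18 tributyl(1-ethoxyvinyl)stannane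
Product: 20 2-(3-{3-acetyl-4-hydroxy-2,6-bis[(4-methylbenzyl)oxy]phenyl}-4-methoxyphenyl)-5,7-bis(benzyloxy)-4H-chromen-4-one, via ethoxyvinyl arene 19 (not isolated)
Conditions: 18 (1.5 equiv), PdCl2(PPh3)2 (5 mol %), toluene, 100 °C; then 1 M HCl, THF, 25 °C
Reagents that add atoms: water, O
Why: Stille coupling with an acetyl anion equivalent followed by mild enol ether hydrolysis delivers the methyl ketone without any Lewis acid, so all four benzyl-type ethers stay in place.

Step 11
Reactants: 20 the o-hydroxyacetophenone of step 10; 21 4-(benzyloxy)benzoyl chloride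
Product: 22 1-[4-(benzyloxy)phenyl]-3-(3-{5-[5,7-bis(benzyloxy)-4-oxo-4H-chromen-2-yl]-2-methoxyphenyl}-6-hydroxy-2,4-bis[(4-methylbenzyl)oxy]phenyl)propane-1,3-dione
Conditions: LiN(SiMe3)2 (4 equiv), THF, −78 °C; 21 (1.1 equiv), −78 to 25 °C; aq NH4Cl
Reagents that add atoms: none
Why: One-flask form of the Baker–Venkataraman synthesis in which the phenoxide-enolate of 20 is aroylated at carbon (any O-aroyl ester rearranges under the same base), and the hindered amide base should leave the chromenone of unit 1 untouched.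

Step 12
Reactants: 22 the β-diketone of step 11
Product: 23 5,7-bis(benzyloxy)-2-(3-{2-[4-(benzyloxy)phenyl]-5,7-bis[(4-methylbenzyl)oxy]-4-oxo-4H-chromen-6-yl}-4-methoxyphenyl)-4H-chromen-4-one
Conditions: conc. HCl (cat.), MeOH–THF 1:1, 60 °C
Reagents that add atoms: none
Why: Acid-catalysed cyclodehydration as in step 8, in which only the para-derived hydroxyl is free, so the pyranone of unit 2 closes through it and the biaryl bond ends at C6'' and not at C8''.

Step 13
Reactants: 23 the fully protected biflavone
Product: 24 6-[5-(5,7-dihydroxy-4-oxo-4H-chromen-2-yl)-2-methoxyphenyl]-5,7-dihydroxy-2-(4-hydroxyphenyl)-4H-chromen-4-one (target CNP0197234.0)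
Conditions: H2 (1 atm), 10% Pd/C, THF–MeOH, 25 °C, stopped at full debenzylation
Reagents that add atoms: none
Why: Catalytic hydrogenolysis cleaves all five benzylic C–O bonds under neutral conditions, leaves the aryl methyl ether untouched and avoids the strong acid that could cause Wessely–Moser isomerisation of the 6-aryl to the 8-aryl chromenone.

Compound list
1 | 2-iodoresorcinol (2-iodobenzene-1,3-diol) | Oc1cccc(O)c1I | starting material
2 | 2-iodo-1,3-bis[(4-methylbenzyl)oxy]benzene | Cc1ccc(COc2cccc(OCc3ccc(C)cc3)c2I)cc1 | intermediate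
3 | 2-{4-iodo-3,5-bis[(4-methylbenzyl)oxy]phenyl}-4,4,5,5-tetramethyl-1,3,2-dioxaborolane (not isolated) | Cc1ccc(COc2cc(B3OC(C)(C)C(C)(C)O3)cc(OCc3ccc(C)cc3)c2I)cc1 | intermediate
4 | 4-iodo-3,5-bis[(4-methylbenzyl)oxy]phenol | Cc1ccc(COc2cc(O)cc(OCc3ccc(C)cc3)c2I)cc1 | intermediate
5 | 2-iodo-5-(methoxymethoxy)-1,3-bis[(4-methylbenzyl)oxy]benzene | COCOc1cc(OCc2ccc(C)cc2)c(I)c(OCc2ccc(C)cc2)c1 | intermediate
6 | chloroacetaldehyde dimethyl acetal (2-chloro-1,1-dimethoxyethane) | COC(CCl)OC | starting material
7 | methoxyethynyllithium (not isolated) | [Li]C#COC | intermediate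
8 | methoxyethynylzinc chloride (not isolated) | COC#C[Zn]Cl | intermediate
9 | 2-(methoxyethynyl)-5-(methoxymethoxy)-1,3-bis[(4-methylbenzyl)oxy]benzene | COC#Cc1c(OCc2ccc(C)cc2)cc(OCOC)cc1OCc1ccc(C)cc1 | intermediate
10 | methyl coumalate (methyl 2-oxo-2H-pyran-5-carboxylate) | COC(=O)c1ccc(=O)oc1 | starting material
11 | methyl 8-methoxy-7-{4-(methoxymethoxy)-2,6-bis[(4-methylbenzyl)oxy]phenyl}-3-oxo-2-oxabicyclo[2.2.2]octa-5,7-diene-6-carboxylate (racemic, not isolated) | O=C1OC2C(C(=O)OC)=CC1C(OC)=C2c1c(OCc2ccc(C)cc2)cc(OCOC)cc1OCc1ccc(C)cc1 | intermediate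
12 | methyl 4-methoxy-3-{4-(methoxymethoxy)-2,6-bis[(4-methylbenzyl)oxy]phenyl}benzoate | COC(=O)c1ccc(OC)c(-c2c(OCc3ccc(C)cc3)cc(OCOC)cc2OCc2ccc(C)cc2)c1 | intermediate
13 | 2,4,6-trihydroxyacetophenone | CC(=O)c1c(O)cc(O)cc1O | starting material
14 | 1-[2,4-bis(benzyloxy)-6-hydroxyphenyl]ethan-1-one | CC(=O)c1c(O)cc(OCc2ccccc2)cc1OCc1ccccc1 | intermediate
15 | 1-[2,4-bis(benzyloxy)-6-hydroxyphenyl]-3-(4-methoxy-3-{4-(methoxymethoxy)-2,6-bis[(4-methylbenzyl)oxy]phenyl}phenyl)propane-1,3-dione (drawn as the diketo tautomer) | COc1ccc(C(=O)CC(=O)c2c(O)cc(OCc3ccccc3)cc2OCc2ccccc2)cc1-c1c(OCc2ccc(C)cc2)cc(OCOC)cc1OCc1ccc(C)cc1 | intermediate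
16 | 5,7-bis(benzyloxy)-2-(3-{4-hydroxy-2,6-bis[(4-methylbenzyl)oxy]phenyl}-4-methoxyphenyl)-4H-chromen-4-one | COc1ccc(-c2cc(=O)c3c(OCc4ccccc4)cc(OCc4ccccc4)cc3o2)cc1-c1c(OCc2ccc(C)cc2)cc(O)cc1OCc1ccc(C)cc1 | intermediate
17 | 5,7-bis(benzyloxy)-2-(3-{4-hydroxy-3-iodo-2,6-bis[(4-methylbenzyl)oxy]phenyl}-4-methoxyphenyl)-4H-chromen-4-one | COc1ccc(-c2cc(=O)c3c(OCc4ccccc4)cc(OCc4ccccc4)cc3o2)cc1-c1c(OCc2ccc(C)cc2)cc(O)c(I)c1OCc1ccc(C)cc1 | intermediate
18 | tributyl(1-ethoxyvinyl)stannane | CCCC[Sn](CCCC)(CCCC)C(=C)OCC | starting material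
19 | 5,7-bis(benzyloxy)-2-(3-{3-(1-ethoxyvinyl)-4-hydroxy-2,6-bis[(4-methylbenzyl)oxy]phenyl}-4-methoxyphenyl)-4H-chromen-4-one (not isolated) | COc1ccc(-c2cc(=O)c3c(OCc4ccccc4)cc(OCc4ccccc4)cc3o2)cc1-c1c(OCc2ccc(C)cc2)cc(O)c(C(=C)OCC)c1OCc1ccc(C)cc1 | intermediate
20 | 2-(3-{3-acetyl-4-hydroxy-2,6-bis[(4-methylbenzyl)oxy]phenyl}-4-methoxyphenyl)-5,7-bis(benzyloxy)-4H-chromen-4-one | COc1ccc(-c2cc(=O)c3c(OCc4ccccc4)cc(OCc4ccccc4)cc3o2)cc1-c1c(OCc2ccc(C)cc2)cc(O)c(C(C)=O)c1OCc1ccc(C)cc1 | intermediate
21 | 4-(benzyloxy)benzoyl chloride | O=C(Cl)c1ccc(OCc2ccccc2)cc1 | starting material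
22 | 1-[4-(benzyloxy)phenyl]-3-(3-{5-[5,7-bis(benzyloxy)-4-oxo-4H-chromen-2-yl]-2-methoxyphenyl}-6-hydroxy-2,4-bis[(4-methylbenzyl)oxy]phenyl)propane-1,3-dione (drawn as the diketo tautomer) | COc1ccc(-c2cc(=O)c3c(OCc4ccccc4)cc(OCc4ccccc4)cc3o2)cc1-c1c(OCc2ccc(C)cc2)cc(O)c(C(=O)CC(=O)c2ccc(OCc3ccccc3)cc2)c1OCc1ccc(C)cc1 | intermediate
23 | 5,7-bis(benzyloxy)-2-(3-{2-[4-(benzyloxy)phenyl]-5,7-bis[(4-methylbenzyl)oxy]-4-oxo-4H-chromen-6-yl}-4-methoxyphenyl)-4H-chromen-4-one | COc1ccc(-c2cc(=O)c3c(OCc4ccccc4)cc(OCc4ccccc4)cc3o2)cc1-c1c(OCc2ccc(C)cc2)cc2oc(-c3ccc(OCc4ccccc4)cc3)cc(=O)c2c1OCc1ccc(C)cc1 | intermediate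
24 | 6-[5-(5,7-dihydroxy-4-oxo-4H-chromen-2-yl)-2-methoxyphenyl]-5,7-dihydroxy-2-(4-hydroxyphenyl)-4H-chromen-4-one (3',6''-biapigenin 4'-methyl ether, no stereocentre) | COc1ccc(-c2cc(=O)c3c(O)cc(O)cc3o2)cc1-c1c(O)cc2oc(-c3ccc(O)cc3)cc(=O)c2c1O | target

Total step count: 13. Longest linear sequence: 12 (steps 1–5 and 7–13; step 6 is a one-step branch).

Steps most likely to fail

**Step 5.**
- The cycloaddition may be slow because the two ortho ethers shield the triple bond.
- Regiocontrol may erode because the electron-rich aryl ring polarises the alkyne against the methoxy group.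
- The alkynyl ether may decay by hydration or oligomerisation before it reacts.
- Fallback: the biaryl bond is made directly instead of building ring B. Iodide 5 is coupled in a Suzuki–Miyaura reaction with purchased [2-methoxy-5-(methoxycarbonyl)phenyl]boronic acid (COC(=O)c1ccc(OC)c(B(O)O)c1). Conditions would be Pd(OAc)2, SPhos, K3PO4, toluene–water, 90 °C. This sets out from 5 and comes back to the route at 12; no new compound is made on the way (F0).

**Step 4.**
- Oxidative addition and transmetalation at the doubly flanked C–I bond may stall.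
- Reductive loss of iodine may compete.
- The product may hydrate during work-up.
- Fallback: the triple bond is made by elimination instead of cross-coupling, setting out from 5. Iodine–magnesium exchange (i-PrMgCl·LiCl, THF, −20 °C) gives the arylmagnesium chloride F1. Acylation of F1 with N,2-dimethoxy-N-methylacetamide (COCC(=O)N(C)OC) gives the aryl methoxymethyl ketone F2. KN(SiMe3)2 and PhNTf2 (THF, −78 °C) trap the chelated enolate as the (Z)-enol triflate F3. KOt-Bu (THF, −78 to 0 °C) then removes triflic acid by anti elimination, and the sequence comes back to the route at 9.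

**Step 10.**
- Transmetalation at the iodide between a hydroxyl and a bulky ether may be slow, so protodeiodination may take over.
- Fallback: the acetyl stage is skipped, setting out from 17. Palladium-catalysed carbonylative alkynylation with 1-(benzyloxy)-4-ethynylbenzene (C#Cc1ccc(OCc2ccccc2)cc1) under CO (PdCl2(dppf), Et2NH, DMF, 60 to 100 °C) gives the o-hydroxyaryl ynone F4. Amine conjugate addition then closes F4 in the 6-endo mode in the same flask. The sequence comes back to the route at 23, by-passing 20 and 22.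

Further compounds
F0 | step 5 | none | none
F1 | step 4 | {4-(methoxymethoxy)-2,6-bis[(4-methylbenzyl)oxy]phenyl}magnesium chloride | COCOc1cc(OCc2ccc(C)cc2)c([Mg]Cl)c(OCc2ccc(C)cc2)c1
F2 | step 4 | 2-methoxy-1-{4-(methoxymethoxy)-2,6-bis[(4-methylbenzyl)oxy]phenyl}ethan-1-one | COCC(=O)c1c(OCc2ccc(C)cc2)cc(OCOC)cc1OCc1ccc(C)cc1
F3 | step 4 | (Z)-2-methoxy-1-{4-(methoxymethoxy)-2,6-bis[(4-methylbenzyl)oxy]phenyl}vinyl trifluoromethanesulfonate | CO/C=C(\OS(=O)(=O)C(F)(F)F)c1c(OCc2ccc(C)cc2)cc(OCOC)cc1OCc1ccc(C)cc1
F4 | step 10 | 5,7-bis(benzyloxy)-2-(3-{3-[3-(4-(benzyloxy)phenyl)propioloyl]-4-hydroxy-2,6-bis[(4-methylbenzyl)oxy]phenyl}-4-methoxyphenyl)-4H-chromen-4-one | COc1ccc(-c2cc(=O)c3c(OCc4ccccc4)cc(OCc4ccccc4)cc3o2)cc1-c1c(OCc2ccc(C)cc2)cc(O)c(C(=O)C#Cc2ccc(OCc3ccccc3)cc2)c1OCc1ccc(C)cc1
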